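## Retrosynthetic overview

1. Target 11 (unit 1 = the 3-linked flavanone with the 4-hydroxyphenyl group, unit 2 = the 8-linked flavanone with the 4-methoxyphenyl group) ⇒ penta-benzyl ether 10, hydrogenolysis last.
2. 10 ⇒ chromone–chromanone 8 + boronic acid 9: asymmetric 1,4-arylation makes C2 of unit 2 (S) and turns racemic unit 1 into separable diastereomers.
3. 8 ⇒ acyclic bis-ketone 4 + aldehyde 5: both pyranone rings close in one pot, ring C of unit 2 (enaminone → chromone) first, then ring C of unit 1 (Knoevenagel/oxa-Michael, trans).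
4. 4 ⇒ two molecules of acetophenone 1 (one as bromo-enaminone 3) by Pd enolate arylation, so the C3(unit 1)–C8(unit 2) bond exists before any heterocycle.
5. Ring order: aromatic rings bought; ring C of unit 2, then ring C of unit 1, same flask; no ring is formed afterwards.

Assumptions: 1 is bought (it is also one step from 2',4',6'-trihydroxyacetophenone and benzyl bromide); the ligand antipode written in step 5 is taken to be the one that gives the S centre, otherwise its mirror image is used.

## Route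

Step 1
Reactants: 1 1-[2,4-bis(benzyloxy)-6-hydroxyphenyl]ethan-1-one
Product: 2 1-[4,6-bis(benzyloxy)-3-bromo-2-hydroxyphenyl]ethan-1-one
Conditions: NBS (1.02 equiv), i-Pr2NH (10 mol %), CH2Cl2, 0 °C
Reagents that add atoms: N-bromosuccinimide, O=C1CCC(=O)N1Br
Why: Amine-assisted electrophilic aromatic bromination goes to the ring carbon ortho to the free, chelated phenol (flanked by OH and one benzyloxy group, not by two benzyloxy groups), and because that phenol is the only oxygen left free to close a pyranone ring, this fixes the later 8-linkage.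

Step 2
Reactants: 2 1-[4,6-bis(benzyloxy)-3-bromo-2-hydroxyphenyl]ethan-1-one
Product: 3 (E)-1-[4,6-bis(benzyloxy)-3-bromo-2-hydroxyphenyl]-3-(dimethylamino)prop-2-en-1-one
Conditions: DMF dimethyl acetal (3 equiv), toluene, 95 °C
Reagents that add atoms: N,N-dimethylformamide dimethyl acetal, COC(OC)N(C)C
Why: Enaminone formation (condensation of the methyl ketone with the amide acetal) supplies C2 and C3 of the future chromone and removes the enolisable acetyl group that would compete in step 3.

Step 3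
Reactants: 3 (E)-1-[4,6-bis(benzyloxy)-3-bromo-2-hydroxyphenyl]-3-(dimethylamino)prop-2-en-1-one + 1 1-[2,4-bis(benzyloxy)-6-hydroxyphenyl]ethan-1-one (1.3 equiv)
Product: 4 (E)-1-{4,6-bis(benzyloxy)-3-[2-(2,4-bis(benzyloxy)-6-hydroxyphenyl)-2-oxoethyl]-2-hydroxyphenyl}-3-(dimethylamino)prop-2-en-1-one
Conditions: Pd2(dba)3 (2.5 mol %), rac-2-(di-tert-butylphosphino)-1,1'-binaphthyl (10 mol %), LiN(SiMe3)2 (4.5 equiv), THF/toluene, 70 °C; aq NH4Cl
Reagents that add atoms: none
Why: Palladium-catalysed α-arylation of a ketone enolate (Buchwald–Hartwig type, for which ortho-bromophenolates are known partners) joins the methyl carbon of 1 to the brominated carbon of 3, the excess amide base carrying both phenols as lithium phenolates and the basic medium preventing benzofuran formation.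

Step 4
Reactants: 4 (E)-1-{4,6-bis(benzyloxy)-3-[2-(2,4-bis(benzyloxy)-6-hydroxyphenyl)-2-oxoethyl]-2-hydroxyphenyl}-3-(dimethylamino)prop-2-en-1-one + 5 4-(benzyloxy)benzaldehyde (1.5 equiv)
Product: 8 racemic trans-5,7-bis(benzyloxy)-2-[4-(benzyloxy)phenyl]-3-[5,7-bis(benzyloxy)-4-oxo-4H-chromen-8-yl]chroman-4-one, via chromone ketone 6 (not isolated), via aryl enone 7 (not isolated)
Conditions: AcOH (5 equiv), EtOH, 60 °C, 2 h; then 5, piperidine (0.3 equiv), 78 °C, 24 h (one pot)
Reagents that add atoms: none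
Why: Acid closes the chromone by intramolecular conjugate addition–elimination of the enaminone (ring C of unit 2), the released dimethylammonium acetate together with piperidinium acetate then drives a Knoevenagel condensation of the benzylic ketone with 5, and the resulting 2'-hydroxy-α-arylchalcone closes by 6-endo oxa-Michael addition (ring C of unit 1), C2 and C3 arising together as the thermodynamically preferred trans (diequatorial) pair through the epimerisable C3, in racemic form.

Step 5
Reactants: 8 racemic trans-5,7-bis(benzyloxy)-2-[4-(benzyloxy)phenyl]-3-[5,7-bis(benzyloxy)-4-oxo-4H-chromen-8-yl]chroman-4-one + 9 4-methoxyphenylboronic acid (4 equiv)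
Product: 10 (2R,3S)-5,7-bis(benzyloxy)-2-[4-(benzyloxy)phenyl]-3-[(2S)-5,7-bis(benzyloxy)-2-(4-methoxyphenyl)-4-oxochroman-8-yl]chroman-4-one
Conditions: [Rh(OH)(cod)]2 (3 mol %), (S)-MeO-F12-BIPHEP (7 mol %), toluene/H2O 10:1, 30 °C, no added base; SiO2 chromatography
Reagents that add atoms: none
Why: Hayashi–Miyaura rhodium-catalysed asymmetric 1,4-addition of the arylboronic acid to the chromone sets C2 of unit 2 as S under ligand control irrespective of the remote unit 1, so the two enantiomers of 8 become two diastereomers, and chromatography keeps 10 with the 2R,3S configuration of unit 1 and removes the diastereomer with the 2S,3R configuration of unit 1 (at most half of the material).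

Step 6
Reactants: 10 (2R,3S)-5,7-bis(benzyloxy)-2-[4-(benzyloxy)phenyl]-3-[(2S)-5,7-bis(benzyloxy)-2-(4-methoxyphenyl)-4-oxochroman-8-yl]chroman-4-one
Product: 11 (2R,3S)-5,7-dihydroxy-2-(4-hydroxyphenyl)-3-[(2S)-5,7-dihydroxy-2-(4-methoxyphenyl)-4-oxochroman-8-yl]chroman-4-one (target)
Conditions: H2 (1 atm), Pd/C (10 wt % Pd), THF/MeOH, 25 °C
Reagents that add atoms: none
Why: Catalytic hydrogenolysis of the five benzyl ethers under neutral conditions leaves the aryl methyl ether, both ketones and all three stereocentres untouched, since neither acid nor base is present to open a flavanone ring.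

## Compound list

1 | 1-[2,4-bis(benzyloxy)-6-hydroxyphenyl]ethan-1-one | CC(=O)c1c(O)cc(OCc2ccccc2)cc1OCc1ccccc1 | starting material
2 | 1-[4,6-bis(benzyloxy)-3-bromo-2-hydroxyphenyl]ethan-1-one | CC(=O)c1c(O)c(Br)c(OCc2ccccc2)cc1OCc1ccccc1 | intermediate
3 | (E)-1-[4,6-bis(benzyloxy)-3-bromo-2-hydroxyphenyl]-3-(dimethylamino)prop-2-en-1-one | CN(C)/C=C/C(=O)c1c(O)c(Br)c(OCc2ccccc2)cc1OCc1ccccc1 | intermediate
4 | (E)-1-{4,6-bis(benzyloxy)-3-[2-(2,4-bis(benzyloxy)-6-hydroxyphenyl)-2-oxoethyl]-2-hydroxyphenyl}-3-(dimethylamino)prop-2-en-1-one | CN(C)/C=C/C(=O)c1c(O)c(CC(=O)c2c(O)cc(OCc3ccccc3)cc2OCc2ccccc2)c(OCc2ccccc2)cc1OCc1ccccc1 | intermediate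
5 | 4-(benzyloxy)benzaldehyde | O=Cc1ccc(OCc2ccccc2)cc1 | starting material
6 | 5,7-bis(benzyloxy)-8-{2-[2,4-bis(benzyloxy)-6-hydroxyphenyl]-2-oxoethyl}-4H-chromen-4-one (not isolated) | O=c1ccoc2c1c(OCc1ccccc1)cc(OCc1ccccc1)c2CC(=O)c1c(O)cc(OCc2ccccc2)cc1OCc1ccccc1 | intermediate
7 | 5,7-bis(benzyloxy)-8-{(1E)-3-[2,4-bis(benzyloxy)-6-hydroxyphenyl]-1-[4-(benzyloxy)phenyl]-3-oxoprop-1-en-2-yl}-4H-chromen-4-one (not isolated; the Z isomer cyclises to the same product) | O=c1ccoc2c1c(OCc1ccccc1)cc(OCc1ccccc1)c2/C(=C\c1ccc(OCc2ccccc2)cc1)C(=O)c1c(O)cc(OCc2ccccc2)cc1OCc1ccccc1 | intermediate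
8 | trans-5,7-bis(benzyloxy)-2-[4-(benzyloxy)phenyl]-3-[5,7-bis(benzyloxy)-4-oxo-4H-chromen-8-yl]chroman-4-one, racemate (SMILES shows the 2R,3S enantiomer; the 2S,3R mirror image is present in equal amount) | O=c1ccoc2c1c(OCc1ccccc1)cc(OCc1ccccc1)c2[C@@H]1C(=O)c2c(OCc3ccccc3)cc(OCc3ccccc3)cc2O[C@H]1c1ccc(OCc2ccccc2)cc1 | intermediate
9 | 4-methoxyphenylboronic acid | COc1ccc(B(O)O)cc1 | starting material
10 | (2R,3S)-5,7-bis(benzyloxy)-2-[4-(benzyloxy)phenyl]-3-[(2S)-5,7-bis(benzyloxy)-2-(4-methoxyphenyl)-4-oxochroman-8-yl]chroman-4-one | COc1ccc([C@@H]2CC(=O)c3c(OCc6ccccc6)cc(OCc6ccccc6)c([C@@H]4C(=O)c5c(OCc6ccccc6)cc(OCc6ccccc6)cc5O[C@H]4c4ccc(OCc6ccccc6)cc4)c3O2)cc1 | intermediate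
11 | (2R,3S)-5,7-dihydroxy-2-(4-hydroxyphenyl)-3-[(2S)-5,7-dihydroxy-2-(4-methoxyphenyl)-4-oxochroman-8-yl]chroman-4-one (CNP0140544.1) | COc1ccc([C@@H]2CC(=O)c3c(O)cc(O)c([C@@H]4C(=O)c5c(O)cc(O)cc5O[C@H]4c4ccc(O)cc4)c3O2)cc1 | target

## Step count and weak points

Total steps: 6. Longest linear sequence: 6 (1 → 2 → 3 → 4 → 8 → 10 → 11).

**Step 3 (enolate arylation with two free phenols and a doubly ortho-substituted bromide).** If the lithium dienolate does not couple, or the ortho benzyl ether is attacked by the arylpalladium intermediate, the bond is made under neutral fluoride-mediated conditions instead. Setting out from 1, Me3SiOTf/Et3N gives the silyl enol ether (1-{2,4-bis(benzyloxy)-6-[(trimethylsilyl)oxy]phenyl}ethenyl)oxy(trimethyl)silane F1. Compound 3 is O-silylated (Me3SiCl, Et3N) to (E)-1-{4,6-bis(benzyloxy)-3-bromo-2-[(trimethylsilyl)oxy]phenyl}-3-(dimethylamino)prop-2-en-1-one F2. F1 and F2 are coupled with Pd2(dba)3/P(t-Bu)3 and ZnF2/CsF in DMF at 80 °C (silyl enol ether arylation). Aqueous methanolic work-up removes the remaining aryl silyl ethers, and the route is rejoined at 4.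

**Step 4 (Knoevenagel condensation at a methylene flanked by two 2,6-disubstituted aryl groups, in the same pot as chromone closure).** If the condensation stalls, or the aldehyde attacks the ring-opened enaminone, the carbon–carbon bond is made first with a stoichiometric enolate. Setting out from 4, LiN(SiMe3)2 (3.3 equiv) in THF at −78 °C followed by 5 gives the aldol adduct (E)-1-{4,6-bis(benzyloxy)-3-[1-(2,4-bis(benzyloxy)-6-hydroxybenzoyl)-2-(4-(benzyloxy)phenyl)-2-hydroxyethyl]-2-hydroxyphenyl}-3-(dimethylamino)prop-2-en-1-one F3 as a diastereomer mixture. Warming F3 in AcOH with catalytic TsOH closes the chromone, ionises the 4-benzyloxybenzylic alcohol and lets the phenol capture the cation (dehydrative cyclisation, trans by equilibration). Both rings still form in one flask, and the route is rejoined at 8.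

**Step 5 (asymmetric arylation of a hindered, electron-rich 5,7-dialkoxychromone, then separation of 10 from its unit-1 diastereomer).** If the 1,4-addition is slow or unselective, the order of bond formation at C2 of unit 2 is reversed. Setting out from 8, oxidative Heck-type C2–H arylation of the chromone with 9 (Pd(OCOCF3)2 catalyst, quinone oxidant) gives the flavone 5,7-bis(benzyloxy)-8-{trans-5,7-bis(benzyloxy)-2-[4-(benzyloxy)phenyl]-4-oxochroman-3-yl}-2-(4-methoxyphenyl)-4H-chromen-4-one F4. Enantioselective conjugate reduction of F4 with the copper hydride made from Cu(OAc)2, DTBM-SEGPHOS (antipode chosen for the S centre) and diethoxymethylsilane then delivers hydride to C2 of unit 2. Chromatography separates 10 from the diastereomer with the 2S,3R configuration of unit 1 as before, and the route is rejoined at 10.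

## Further compounds

F1 | step 3 | (1-{2,4-bis(benzyloxy)-6-[(trimethylsilyl)oxy]phenyl}ethenyl)oxy(trimethyl)silane | C=C(O[Si](C)(C)C)c1c(O[Si](C)(C)C)cc(OCc2ccccc2)cc1OCc1ccccc1
F2 | step 3 | (E)-1-{4,6-bis(benzyloxy)-3-bromo-2-[(trimethylsilyl)oxy]phenyl}-3-(dimethylamino)prop-2-en-1-one | CN(C)/C=C/C(=O)c1c(O[Si](C)(C)C)c(Br)c(OCc2ccccc2)cc1OCc1ccccc1
F3 | step 4 | (E)-1-{4,6-bis(benzyloxy)-3-[1-(2,4-bis(benzyloxy)-6-hydroxybenzoyl)-2-(4-(benzyloxy)phenyl)-2-hydroxyethyl]-2-hydroxyphenyl}-3-(dimethylamino)prop-2-en-1-one, diastereomer mixture at the two new sp3 centres | CN(C)/C=C/C(=O)c1c(O)c(C(C(O)c2ccc(OCc3ccccc3)cc2)C(=O)c2c(O)cc(OCc3ccccc3)cc2OCc2ccccc2)c(OCc2ccccc2)cc1OCc1ccccc1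
F4 | step 5 | 5,7-bis(benzyloxy)-8-{trans-5,7-bis(benzyloxy)-2-[4-(benzyloxy)phenyl]-4-oxochroman-3-yl}-2-(4-methoxyphenyl)-4H-chromen-4-one, racemate (2R,3S enantiomer shown) | COc1ccc(-c2cc(=O)c3c(OCc6ccccc6)cc(OCc6ccccc6)c([C@@H]4C(=O)c5c(OCc6ccccc6)cc(OCc6ccccc6)cc5O[C@H]4c4ccc(OCc6ccccc6)cc4)c3o2)cc1
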